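Ring C of the isoflavanone is opened at two bonds that sit ortho to one another on ring A: O1–C8a and C4–C4a. Ring A therefore enters as a 3,5-dioxygenated benzyne and the O1–C2–C3–C4 chain as an enantiopure 3-aryloxetan-2-one that already carries ring B and the C3 stereocentre. In one operation the aryne inserts into the acyl–oxygen bond of the strained lactone, forms both bonds and expands the four-membered ring to the chroman-4-one. The aryne comes from a 2-silylaryl triflate (from phloroglucinol); the lactone from an auxiliary-controlled hydroxymethylation of the ring B arylacetic acid. Prenylation of a C5′ bromide and acetal removal finish the synthesis.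

Key step: step 13

Remark: numbering follows chroman-4-one (O1, C2, C3, C4, C4a, C5–C8, C8a; ring B primed). The target is the (3R) isomer (C4 > C2 > C1′ > H); the same spatial arrangement is (R) in lactone 19 and acids 17 and 18. The two coupling partners and their product were checked against the target for regiochemistry and configuration and needed no correction.

Step 1
Reactants: 1 phloroglucinol
Product: 2 3,5-bis(methoxymethoxy)phenol
Conditions: MOMCl (2.0 equiv), iPr2NEt, DMF, 0 °C to rt
Reagents that add atoms: chloromethyl methyl ether, COCCl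
Why: Phenol O-alkylation (methoxymethyl ether formation): two equivalents of the chloromethyl ether should give the bis-acetal as the main component of a statistical mixture, from which the mono- and tris-ethers are removed by chromatography.

Step 2
Reactants: 2 3,5-bis(methoxymethoxy)phenol
Product: 3 2-bromo-3,5-bis(methoxymethoxy)phenol
Conditions: NBS (1.0 equiv), CH2Cl2, –78 to –40 °C
Reagents that add atoms: N-bromosuccinimide, O=C1CCC(=O)N1Br
Why: Electrophilic aromatic bromination: NBS at low temperature in a non-coordinating solvent should deliver bromine ortho to the free hydroxyl (hydrogen-bonded delivery, two equivalent ortho sites), the para site being shielded by two flanking acetal groups.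

Step 3
Reactants: 3 2-bromo-3,5-bis(methoxymethoxy)phenol
Product: 6 3,5-bis(methoxymethoxy)-2-(trimethylsilyl)phenyl trifluoromethanesulfonate, via aryl trimethylsilyl ether 4 (not isolated), via lithium 2-silylphenolate 5 (not isolated)
Conditions: HMDS, THF, 65 °C, then evaporation; n-BuLi, THF, –78 °C; PhNTf2, –78 °C to rt
Reagents that add atoms: hexamethyldisilazane, C[Si](C)(C)N[Si](C)(C)C; N-phenylbis(trifluoromethanesulfonimide), O=S(=O)(N(c1ccccc1)S(=O)(=O)C(F)(F)F)C(F)(F)F
Why: O-Silylation, bromine–lithium exchange, anionic O→C 1,3-silyl shift (retro-Brook rearrangement) and O-triflation form the established one-flask route to ortho-silylaryl triflates; exchange at –78 °C outruns ortho-lithiation beside the acetals, and PhNTf2 replaces triflic anhydride so that the acetals are not activated.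

Step 4
Reactants: 7 2,3-dihydroxy-4-methoxybenzaldehyde
Product: 8 5-bromo-2,3-dihydroxy-4-methoxybenzaldehyde
Conditions: Br2 (1.0 equiv), NaOAc, AcOH, 15 °C
Reagents that add atoms: bromine, BrBr
Why: Electrophilic aromatic bromination should go to C5, which is para to the 2-hydroxyl, ortho to the methoxy group and meta to the formyl group, whereas C6 is ortho to the deactivating aldehyde.

Step 5
Reactants: 8 5-bromo-2,3-dihydroxy-4-methoxybenzaldehyde
Product: 9 5-bromo-4-methoxy-2,3-bis(methoxymethoxy)benzaldehyde
Conditions: MOMCl (3 equiv), iPr2NEt, CH2Cl2, 0 °C to rt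
Reagents that add atoms: chloromethyl methyl ether, COCCl
Why: Phenol O-alkylation (methoxymethyl ether formation) masks the catechol with the same acetal used on ring A, so that one mild final operation removes all four groups.

Step 6
Reactants: 9 5-bromo-4-methoxy-2,3-bis(methoxymethoxy)benzaldehyde
Product: 10 2-[5-bromo-4-methoxy-2,3-bis(methoxymethoxy)phenyl]acetonitrile
Conditions: TosMIC, t-BuOK, DME, –40 °C; then MeOH, 65 °C
Reagents that add atoms: p-toluenesulfonylmethyl isocyanide, Cc1ccc(cc1)S(=O)(=O)C[N+]#[C-]
Why: van Leusen reductive cyanation: addition of metalated TosMIC to the aldehyde, fragmentation of the oxazoline and methanolysis of the N-formyl intermediate should give the one-carbon-homologated nitrile under basic conditions that the acetals and the aryl bromide tolerate.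

Step 7
Reactants: 10 2-[5-bromo-4-methoxy-2,3-bis(methoxymethoxy)phenyl]acetonitrile
Product: 11 2-[5-bromo-4-methoxy-2,3-bis(methoxymethoxy)phenyl]acetic acid
Conditions: KOH, EtOH/H2O, 85 °C; then 1 M HCl to pH 3, 0 °C
Reagents that add atoms: water, O; potassium hydroxide, [K+].[OH-]
Why: Alkaline nitrile hydrolysis gives the arylacetic acid; the acetals and the aryl bromide are stable to hydroxide and to the brief cold acidification.

Step 8
Reactants: 11 2-[5-bromo-4-methoxy-2,3-bis(methoxymethoxy)phenyl]acetic acid
Product: 13 (4S)-4-benzyl-3-{2-[5-bromo-4-methoxy-2,3-bis(methoxymethoxy)phenyl]acetyl}-1,3-oxazolidin-2-one, via mixed pivalic anhydride 12 (not isolated)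
Conditions: PivCl, Et3N, THF, –20 °C; then (S)-4-benzyl-2-oxazolidinone, LiCl, –20 °C to rt
Reagents that add atoms: (S)-4-benzyl-1,3-oxazolidin-2-one, O=C1N[C@@H](Cc2ccccc2)CO1
Why: N-Acylation of the oxazolidinone auxiliary through the mixed pivalic anhydride (LiCl/Et3N variant) attaches the Evans auxiliary without strong base.

Step 9
Reactants: 13 (4S)-4-benzyl-3-{2-[5-bromo-4-methoxy-2,3-bis(methoxymethoxy)phenyl]acetyl}-1,3-oxazolidin-2-one
Product: 15 (4S)-4-benzyl-3-{(2R)-2-[5-bromo-4-methoxy-2,3-bis(methoxymethoxy)phenyl]-3-[(triisopropylsilyl)oxy]propanoyl}-1,3-oxazolidin-2-one, via sodium Z-enolate 14 (not isolated)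
Conditions: NaN(SiMe3)2, THF, –78 °C; then iPr3SiOCH2Cl, –78 to –40 °C
Reagents that add atoms: (triisopropylsiloxy)methyl chloride, CC(C)[Si](OCCl)(C(C)C)C(C)C
Why: Evans asymmetric alkylation: the chelated sodium Z-enolate is alkylated by the α-chloro ether on the face opposite the C4 benzyl group of the (S)-auxiliary, which sets the future C3 as (R); the minor diastereomer is removed by chromatography so that a single stereoisomer is carried on, and the oxygen arrives as a silyl ether without any Lewis acid that would attack the acetals.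

Step 10
Reactants: 15 (4S)-4-benzyl-3-{(2R)-2-[5-bromo-4-methoxy-2,3-bis(methoxymethoxy)phenyl]-3-[(triisopropylsilyl)oxy]propanoyl}-1,3-oxazolidin-2-one
Product: 17 (2R)-2-[5-bromo-4-methoxy-2,3-bis(methoxymethoxy)phenyl]-3-[(triisopropylsilyl)oxy]propanoic acid, via peroxy acid 16 (not isolated)
Conditions: LiOH, 30% H2O2, THF/H2O, 0 °C; Na2SO3; then 1 M HCl to pH 3
Reagents that add atoms: hydrogen peroxide, OO
Why: Hydroperoxide cleavage of the N-acyloxazolidinone attacks the exocyclic carbonyl selectively at 0 °C and is the standard release of α-aryl acids without epimerisation; sulfite reduces the peroxy acid.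

Step 11
Reactants: 17 (2R)-2-[5-bromo-4-methoxy-2,3-bis(methoxymethoxy)phenyl]-3-[(triisopropylsilyl)oxy]propanoic acid
Product: 18 (2R)-2-[5-bromo-4-methoxy-2,3-bis(methoxymethoxy)phenyl]-3-hydroxypropanoic acid
Conditions: Bu4NF, THF, 0 °C to rt; then 1 M HCl to pH 3, 0 °C
Reagents that add atoms: none
Why: Fluoride desilylation of the primary silyl ether is carried out on the carboxylate, whose α-hydrogen is not acidic, so the benzylic stereocentre is not at risk.

Step 12
Reactants: 18 (2R)-2-[5-bromo-4-methoxy-2,3-bis(methoxymethoxy)phenyl]-3-hydroxypropanoic acid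
Product: 19 (3R)-3-[5-bromo-4-methoxy-2,3-bis(methoxymethoxy)phenyl]oxetan-2-one
Conditions: PPh3, DIAD, THF, –78 to –10 °C
Reagents that add atoms: none
Why: Mitsunobu lactonisation by hydroxyl activation: the carboxylate displaces the primary alkoxyphosphonium group in a 4-exo-tet closure, so the carboxyl carbon is never activated next to the acidic benzylic C–H and the stereocentre, which is not a reacting atom, is retained.

Step 13
Reactants: 6 3,5-bis(methoxymethoxy)-2-(trimethylsilyl)phenyl trifluoromethanesulfonate; 19 (3R)-3-[5-bromo-4-methoxy-2,3-bis(methoxymethoxy)phenyl]oxetan-2-one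
Product: 21 (3R)-3-[5-bromo-4-methoxy-2,3-bis(methoxymethoxy)phenyl]-5,7-bis(methoxymethoxy)chroman-4-one, via 3,5-bis(methoxymethoxy)benzyne 20 (not isolated)
Conditions: TBAT [Bu4N][Ph3SiF2] (2.0 equiv), 6 (1.8 equiv, slow addition), MeCN/toluene, 25 °C
Reagents that add atoms: none
Why: Proposed new method: fluoride from the non-basic silicate releases benzyne 20, the ring oxygen of the strained lactone (only weakly conjugated with its carbonyl in the four-membered ring) adds to the aryne carbon remote from the flanking acetal, and the aryl anion so placed next to that acetal attacks the acyloxonium-activated carbonyl carbon, after which the acyl–oxygen bond breaks with release of ring strain. The closest known reaction types are aryne σ-insertion into the N–acyl bond of ureas and lactams, the acyl-alkylation of arynes by β-keto esters and the C–O insertion of arynes into carboxylic acids that gives ortho-hydroxyaryl ketones. Ring C is closed by two-atom ring expansion of the oxetanone: O-arylation, then a 4-exo-trig attack of the aryl anion on the acyl carbon and fragmentation of the fused four-membered intermediate, which forms O1–C8a and C4–C4a. No stereocentre is formed; C3 is carried over from 19 because no bond at that carbon is touched and the medium is aprotic, non-basic and at room temperature. The step needs regioselective aryne capture (oxygen at C8a, acyl carbon at C4a beside the C5 oxygen), which the inductive polarisation of the aryne by the flanking acetal oxygen secures, and chemoselectivity for the ring oxygen over the carbonyl oxygen, which is the open point.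

Step 14
Reactants: 21 (3R)-3-[5-bromo-4-methoxy-2,3-bis(methoxymethoxy)phenyl]-5,7-bis(methoxymethoxy)chroman-4-one
Product: 22 (3R)-3-[4-methoxy-2,3-bis(methoxymethoxy)-5-(3-methylbut-2-en-1-yl)phenyl]-5,7-bis(methoxymethoxy)chroman-4-one
Conditions: Me2C=CHCH2SnBu3, Pd(PPh3)4 (10 mol %), DMF, 90 °C
Reagents that add atoms: tributyl(3-methylbut-2-en-1-yl)stannane, CCCC[Sn](CCCC)(CCCC)CC=C(C)C
Why: Stille cross-coupling under neutral conditions: oxidative addition of zerovalent palladium into the C5′–Br bond, transmetalation from the allylic stannane and reductive elimination at the unsubstituted allyl terminus should give the linear prenyl group, and with no base present the C3–H next to the ketone is not deprotonated.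

Step 15
Reactants: 22 (3R)-3-[4-methoxy-2,3-bis(methoxymethoxy)-5-(3-methylbut-2-en-1-yl)phenyl]-5,7-bis(methoxymethoxy)chroman-4-one
Product: 23 (3R)-3-[2,3-dihydroxy-4-methoxy-5-(3-methylbut-2-en-1-yl)phenyl]-5,7-dihydroxychroman-4-one (CNP0141716.1)
Conditions: ZnBr2, n-PrSH, CH2Cl2, 0 °C
Reagents that add atoms: none
Why: Lewis acid-assisted cleavage of the four methoxymethyl ethers with thiol capture of the methoxymethyl cation should be complete within minutes at 0 °C without Brønsted acid or base, which should spare the trisubstituted alkene, the aryl methyl ether and the configuration at C3.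

Compound list
1 | phloroglucinol | Oc1cc(O)cc(O)c1 | starting material
2 | 3,5-bis(methoxymethoxy)phenol | COCOc1cc(O)cc(OCOC)c1 | intermediate
3 | 2-bromo-3,5-bis(methoxymethoxy)phenol | COCOc1cc(O)c(Br)c(OCOC)c1 | intermediate
4 | [2-bromo-3,5-bis(methoxymethoxy)phenoxy]trimethylsilane | COCOc1cc(O[Si](C)(C)C)c(Br)c(OCOC)c1 | intermediate (not isolated)
5 | lithium 3,5-bis(methoxymethoxy)-2-(trimethylsilyl)phenolate | [Li+].[O-]c1cc(OCOC)cc(OCOC)c1[Si](C)(C)C | intermediate (not isolated)
6 | 3,5-bis(methoxymethoxy)-2-(trimethylsilyl)phenyl trifluoromethanesulfonate | COCOc1cc(OCOC)c([Si](C)(C)C)c(OS(=O)(=O)C(F)(F)F)c1 | intermediate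
7 | 2,3-dihydroxy-4-methoxybenzaldehyde | COc1ccc(C=O)c(O)c1O | starting material
8 | 5-bromo-2,3-dihydroxy-4-methoxybenzaldehyde | COc1c(Br)cc(C=O)c(O)c1O | intermediate
9 | 5-bromo-4-methoxy-2,3-bis(methoxymethoxy)benzaldehyde | COc1c(Br)cc(C=O)c(OCOC)c1OCOC | intermediate
10 | 2-[5-bromo-4-methoxy-2,3-bis(methoxymethoxy)phenyl]acetonitrile | COc1c(Br)cc(CC#N)c(OCOC)c1OCOC | intermediate
11 | 2-[5-bromo-4-methoxy-2,3-bis(methoxymethoxy)phenyl]acetic acid | COc1c(Br)cc(CC(=O)O)c(OCOC)c1OCOC | intermediate
12 | mixed anhydride of 11 with pivalic acid | COc1c(Br)cc(CC(=O)OC(=O)C(C)(C)C)c(OCOC)c1OCOC | intermediate (not isolated)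
13 | (4S)-4-benzyl-3-{2-[5-bromo-4-methoxy-2,3-bis(methoxymethoxy)phenyl]acetyl}-1,3-oxazolidin-2-one | COc1c(Br)cc(CC(=O)N2[C@@H](Cc3ccccc3)COC2=O)c(OCOC)c1OCOC | intermediate
14 | sodium (Z)-enolate of 13 | COc1c(Br)cc(/C=C(\[O-])N2[C@@H](Cc3ccccc3)COC2=O)c(OCOC)c1OCOC.[Na+] | intermediate (not isolated)
15 | (4S)-4-benzyl-3-{(2R)-2-[5-bromo-4-methoxy-2,3-bis(methoxymethoxy)phenyl]-3-[(triisopropylsilyl)oxy]propanoyl}-1,3-oxazolidin-2-one | COc1c(Br)cc([C@H](CO[Si](C(C)C)(C(C)C)C(C)C)C(=O)N2[C@@H](Cc3ccccc3)COC2=O)c(OCOC)c1OCOC | intermediate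
16 | (2R)-2-[5-bromo-4-methoxy-2,3-bis(methoxymethoxy)phenyl]-3-[(triisopropylsilyl)oxy]propaneperoxoic acid | COc1c(Br)cc([C@H](CO[Si](C(C)C)(C(C)C)C(C)C)C(=O)OO)c(OCOC)c1OCOC | intermediate (not isolated)
17 | (2R)-2-[5-bromo-4-methoxy-2,3-bis(methoxymethoxy)phenyl]-3-[(triisopropylsilyl)oxy]propanoic acid | COc1c(Br)cc([C@H](CO[Si](C(C)C)(C(C)C)C(C)C)C(=O)O)c(OCOC)c1OCOC | intermediate
18 | (2R)-2-[5-bromo-4-methoxy-2,3-bis(methoxymethoxy)phenyl]-3-hydroxypropanoic acid | COc1c(Br)cc([C@H](CO)C(=O)O)c(OCOC)c1OCOC | intermediate
19 | (3R)-3-[5-bromo-4-methoxy-2,3-bis(methoxymethoxy)phenyl]oxetan-2-one | COc1c(Br)cc([C@@H]2COC2=O)c(OCOC)c1OCOC | intermediate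
20 | 3,5-bis(methoxymethoxy)benzyne | COCOC1=CC(OCOC)=CC#C1 | intermediate (not isolated)
21 | (3R)-3-[5-bromo-4-methoxy-2,3-bis(methoxymethoxy)phenyl]-5,7-bis(methoxymethoxy)chroman-4-one | COc1c(Br)cc([C@@H]2COc3cc(OCOC)cc(OCOC)c3C2=O)c(OCOC)c1OCOC | intermediate
22 | (3R)-3-[4-methoxy-2,3-bis(methoxymethoxy)-5-(3-methylbut-2-en-1-yl)phenyl]-5,7-bis(methoxymethoxy)chroman-4-one | COc1c(CC=C(C)C)cc([C@@H]2COc3cc(OCOC)cc(OCOC)c3C2=O)c(OCOC)c1OCOC | intermediate
23 | (3R)-3-[2,3-dihydroxy-4-methoxy-5-(3-methylbut-2-en-1-yl)phenyl]-5,7-dihydroxychroman-4-one | COc1c(CC=C(C)C)cc([C@@H]2COc3cc(O)cc(O)c3C2=O)c(O)c1O | target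

Total step count: 15 (3 for the ring A fragment, 9 for the lactone, 3 from the coupling to the target).
Longest linear sequence: 12 steps (7 to 23, steps 4–15).

Steps most likely to fail

1. Step 13. The aryne may be captured through the lactone carbonyl oxygen instead of the ring oxygen. Fluoride may open or enolise the lactone, with loss of the C3 configuration or elimination to the acrylate. Excess aryne may arylate the product further. Fallback (known chemistry, etherification followed by intramolecular Friedel–Crafts acylation), setting out from 15 and returning at 21: the silyl ether of 15 is cleaved with HF·pyridine in THF/pyridine to the β-hydroxy imide F1. Mitsunobu etherification of F1 with phenol 2 (PPh3, DIAD, THF) gives the aryl ether imide F2. LiOH/H2O2 at 0 °C releases the aryloxy acid F3. Trifluoroacetic anhydride in CH2Cl2 at 0 °C then acylates the electron-rich ring at either of the two equivalent positions ortho to the ether oxygen and gives 21.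

2. Step 14. Allylic transposition during transmetalation and reductive elimination may give the branched 1,1-dimethylallyl isomer. Oxidative addition into the electron-rich, ortho-flanked C–Br bond may be slow and lead to protodebromination. Prolonged heating may epimerise C3. Fallback, setting out from 21 and returning at 22: Stille coupling with allyltributylstannane (Pd(PPh3)4, toluene, 100 °C), which has no regiochemical ambiguity, gives the 5′-allyl isoflavanone F4. Cross-metathesis of F4 with excess 2-methylbut-2-ene (second-generation Grubbs catalyst, CH2Cl2, 40 °C) converts the allyl into the prenyl group and gives 22.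

3. Step 2. Bromination may occur para to the hydroxyl, between the two acetal groups, or twice, and a para-bromide cannot undergo the silyl shift of step 3. Fallback (directed ortho-metalation instead of electrophilic bromination), setting out from 2 and returning at 6: carbamoylation (ClC(O)NEt2, NaH, THF) gives the diethylcarbamate F5. Lithiation between the carbamate and the neighbouring acetal oxygen (s-BuLi, TMEDA, THF, –78 °C) and quenching with Me3SiCl gives the ortho-silyl carbamate F6. Reductive removal of the carbamate (LiAlH4, THF, 0 °C) gives the silylphenol F7, and triflation (NaH, PhNTf2, THF) gives 6.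

Further compounds
F1 | step 13 | (4S)-4-benzyl-3-{(2R)-2-[5-bromo-4-methoxy-2,3-bis(methoxymethoxy)phenyl]-3-hydroxypropanoyl}-1,3-oxazolidin-2-one | COc1c(Br)cc([C@H](CO)C(=O)N2[C@@H](Cc3ccccc3)COC2=O)c(OCOC)c1OCOC
F2 | step 13 | (4S)-4-benzyl-3-{(2R)-3-[3,5-bis(methoxymethoxy)phenoxy]-2-[5-bromo-4-methoxy-2,3-bis(methoxymethoxy)phenyl]propanoyl}-1,3-oxazolidin-2-one | COc1c(Br)cc([C@H](COc2cc(OCOC)cc(OCOC)c2)C(=O)N2[C@@H](Cc3ccccc3)COC2=O)c(OCOC)c1OCOC
F3 | step 13 | (2R)-3-[3,5-bis(methoxymethoxy)phenoxy]-2-[5-bromo-4-methoxy-2,3-bis(methoxymethoxy)phenyl]propanoic acid | COc1c(Br)cc([C@H](COc2cc(OCOC)cc(OCOC)c2)C(=O)O)c(OCOC)c1OCOC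
F4 | step 14 | (3R)-3-[5-allyl-4-methoxy-2,3-bis(methoxymethoxy)phenyl]-5,7-bis(methoxymethoxy)chroman-4-one | COc1c(CC=C)cc([C@@H]2COc3cc(OCOC)cc(OCOC)c3C2=O)c(OCOC)c1OCOC
F5 | step 2 | 3,5-bis(methoxymethoxy)phenyl N,N-diethylcarbamate | COCOc1cc(OC(=O)N(CC)CC)cc(OCOC)c1
F6 | step 2 | 3,5-bis(methoxymethoxy)-2-(trimethylsilyl)phenyl N,N-diethylcarbamate | COCOc1cc(OC(=O)N(CC)CC)c([Si](C)(C)C)c(OCOC)c1
F7 | step 2 | 3,5-bis(methoxymethoxy)-2-(trimethylsilyl)phenol | COCOc1cc(O)c([Si](C)(C)C)c(OCOC)c1
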